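## Retrosynthetic overview

1. The bridgehead prenyl group is carried as an (E)-but-2-enyl group and unmasked last by cross-metathesis.
2. The five-membered ring (second ring, closed last) is opened at the bond between the methyl-bearing ring carbon and the prenyl CH: a 5-exo oxidative radical cyclisation with O2 capture, which also installs the exo C(CH3)2OH.
3. Key bond: the quaternary carbon–CH2 bond is made by a dearomatising Claisen [3,3] shift of an aryl (S)-but-3-en-2-yl ether, with chair 1,3-chirality transfer; the prenyl arm arrives just before by an aromatic Claisen shift of a para 1,1-dimethylallyl ether.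
4. Both ethers are put on the acylphloroglucinol: propargylation/semihydrogenation at the para oxygen, then Mitsunobu at the free ortho oxygen.
5. The six-membered ring is bought as 2,4,6-trihydroxytoluene and acylated with (R)-2-methylbutanoic acid. Ring order: six-membered ring (bought), then five-membered ring (step 6).

Assumption: the target is one drawn tautomer of a freely tautomerising enolised triketone, and (2R)-2-methylbutanoic acid and both enantiomers of but-3-en-2-ol are bought enantiopure.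

## Route

Step 1
Reactants: 1 2-methylbenzene-1,3,5-triol (2,4,6-trihydroxytoluene); 2 (2R)-2-methylbutanoic acid
Product: 4 (2R)-2-methyl-1-(2,4,6-trihydroxy-3-methylphenyl)butan-1-one, via (2R)-2-methylbutanoyl chloride 3 (not isolated)
Conditions: 2, (COCl)2, DMF (cat.), CH2Cl2, 0 °C to rt; then 1, AlCl3, PhNO2, 0 °C to rt; aq. HCl work-up
Reagents that add atoms: none
Why: Friedel–Crafts acylation at one of the two equivalent free ring positions of 1; AlCl3 at or below room temperature does not enolise the α-branched acyl group, so the bought stereocentre is kept.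

Step 2
Reactants: 4 (2R)-2-methyl-1-(2,4,6-trihydroxy-3-methylphenyl)butan-1-one; 5 3-chloro-3-methylbut-1-yne
Product: 6 (2R)-1-{2,6-dihydroxy-3-methyl-4-[(2-methylbut-3-yn-2-yl)oxy]phenyl}-2-methylbutan-1-one
Conditions: K2CO3, KI (cat.), acetone, 56 °C
Reagents that add atoms: none
Why: Williamson-type O-propargylation; only the para hydroxyl is free of the hydrogen bond to the ketone and is the most acidic, so it alone is etherified.

Step 3
Reactants: 6 (2R)-1-{2,6-dihydroxy-3-methyl-4-[(2-methylbut-3-yn-2-yl)oxy]phenyl}-2-methylbutan-1-one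
Product: 7 (2R)-1-{2,6-dihydroxy-3-methyl-4-[(2-methylbut-3-en-2-yl)oxy]phenyl}-2-methylbutan-1-one
Conditions: H2 (1 atm), Pd/CaCO3 poisoned with Pb(OAc)2, quinoline, EtOAc, rt
Reagents that add atoms: none
Why: Lindlar-type semihydrogenation stops at the terminal alkene and leaves the aryl ketone and the tertiary ether untouched, giving the 1,1-dimethylallyl ether.

Step 4
Reactants: 7 (2R)-1-{2,6-dihydroxy-3-methyl-4-[(2-methylbut-3-en-2-yl)oxy]phenyl}-2-methylbutan-1-one; 8 (2R)-but-3-en-2-ol
Product: 9 (2R)-1-{6-[(2S)-but-3-en-2-yloxy]-2-hydroxy-3-methyl-4-[(2-methylbut-3-en-2-yl)oxy]phenyl}-2-methylbutan-1-one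
Conditions: PPh3, DIAD, THF, 0 °C to rt
Reagents that add atoms: none
Why: Mitsunobu etherification with SN2 inversion (R alcohol to S ether); the para oxygen is blocked and the hydroxyl between methyl and acyl is the more hindered and more strongly chelated, so the hydroxyl next to the free ring position reacts.

Step 5
Reactants: 9 (2R)-1-{6-[(2S)-but-3-en-2-yloxy]-2-hydroxy-3-methyl-4-[(2-methylbut-3-en-2-yl)oxy]phenyl}-2-methylbutan-1-one
Product: 11 (6S)-6-[(2E)-but-2-en-1-yl]-3,5-dihydroxy-4-methyl-2-[(2R)-2-methylbutanoyl]-6-(3-methylbut-2-en-1-yl)cyclohexa-2,4-dien-1-one, via C-prenylated aryl butenyl ether 10 (not isolated)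
Conditions: degassed toluene, 85 °C; then 135 °C (sealed tube)
Reagents that add atoms: none
Why: Two consecutive aromatic Claisen [3,3] rearrangements: the tertiary ether shifts first to the only unsubstituted ortho carbon and rearomatises to 10, then the (S) ether shifts through a chair transition state (methyl pseudo-equatorial) to the now prenylated ortho carbon, the other ortho carbon being blocked by the acyl group, which sets the quaternary stereocentre (6S) and the (E)-alkene by 1,3-chirality transfer.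

Step 6
Reactants: 11 (6S)-6-[(2E)-but-2-en-1-yl]-3,5-dihydroxy-4-methyl-2-[(2R)-2-methylbutanoyl]-6-(3-methylbut-2-en-1-yl)cyclohexa-2,4-dien-1-one
Product: 13 (1S,5S,6S)-1-[(2E)-but-2-en-1-yl]-4-hydroxy-6-(2-hydroxypropan-2-yl)-5-methyl-3-[(2R)-2-methylbutanoyl]bicyclo[3.2.1]oct-3-ene-2,8-dione, via tertiary hydroperoxide 12 (not isolated)
Conditions: Mn(OAc)3·2H2O (20 mol %), O2 (1 atm), AcOH, rt; then PPh3, CH2Cl2, 0 °C
Reagents that add atoms: dioxygen, O=O
Why: Oxidative radical cyclisation: the manganese enolate gives the radical at the methyl-bearing ring carbon, which closes 5-exo-trig onto the more electron-rich trisubstituted prenyl alkene; the ring closure forces the methyl bridgehead cis to the quaternary centre, the C(CH3)2 terminus sits exo (syn to the one-carbon bridge, away from the enolised diketone bridge), O2 traps the tertiary radical and PPh3 reduces the hydroperoxide.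

Step 7
Reactants: 13 (1S,5S,6S)-1-[(2E)-but-2-en-1-yl]-4-hydroxy-6-(2-hydroxypropan-2-yl)-5-methyl-3-[(2R)-2-methylbutanoyl]bicyclo[3.2.1]oct-3-ene-2,8-dione; 14 2-methylbut-2-ene
Product: 15 (1S,5S,6S)-4-hydroxy-6-(2-hydroxypropan-2-yl)-5-methyl-3-[(2R)-2-methylbutanoyl]-1-(3-methylbut-2-en-1-yl)bicyclo[3.2.1]oct-3-ene-2,8-dione
Conditions: 14 (excess), second-generation Grubbs catalyst RuCl2(=CHPh)(PCy3)(H2IMes) (5 mol %), CH2Cl2, 40 °C
Reagents that add atoms: none
Why: Olefin cross-metathesis exchanges the ethylidene terminus of the butenyl group for isopropylidene (crotyl to prenyl) without touching any stereocentre.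

## Compound list

1 | 2-methylbenzene-1,3,5-triol (2,4,6-trihydroxytoluene) | Cc1c(O)cc(O)cc1O | starting material
2 | (2R)-2-methylbutanoic acid | CC[C@@H](C)C(=O)O | starting material
3 | (2R)-2-methylbutanoyl chloride | CC[C@@H](C)C(Cl)=O | intermediate
4 | (2R)-2-methyl-1-(2,4,6-trihydroxy-3-methylphenyl)butan-1-one | CC[C@@H](C)C(=O)c1c(O)c(C)c(O)cc1O | intermediate
5 | 3-chloro-3-methylbut-1-yne | C#CC(C)(C)Cl | starting material
6 | (2R)-1-{2,6-dihydroxy-3-methyl-4-[(2-methylbut-3-yn-2-yl)oxy]phenyl}-2-methylbutan-1-one | CC[C@@H](C)C(=O)c1c(O)c(C)c(OC(C)(C)C#C)cc1O | intermediate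
7 | (2R)-1-{2,6-dihydroxy-3-methyl-4-[(2-methylbut-3-en-2-yl)oxy]phenyl}-2-methylbutan-1-one | CC[C@@H](C)C(=O)c1c(O)c(C)c(OC(C)(C)C=C)cc1O | intermediate
8 | (2R)-but-3-en-2-ol | C[C@@H](O)C=C | starting material
9 | (2R)-1-{6-[(2S)-but-3-en-2-yloxy]-2-hydroxy-3-methyl-4-[(2-methylbut-3-en-2-yl)oxy]phenyl}-2-methylbutan-1-one | CC[C@@H](C)C(=O)c1c(O)c(C)c(OC(C)(C)C=C)cc1O[C@@H](C)C=C | intermediate
10 | (2R)-1-{2-[(2S)-but-3-en-2-yloxy]-4,6-dihydroxy-5-methyl-3-(3-methylbut-2-en-1-yl)phenyl}-2-methylbutan-1-one | CC[C@@H](C)C(=O)c1c(O)c(C)c(O)c(CC=C(C)C)c1O[C@@H](C)C=C | intermediate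
11 | (6S)-6-[(2E)-but-2-en-1-yl]-3,5-dihydroxy-4-methyl-2-[(2R)-2-methylbutanoyl]-6-(3-methylbut-2-en-1-yl)cyclohexa-2,4-dien-1-one | CC[C@@H](C)C(=O)C1=C(O)C(C)=C(O)[C@@](CC=C(C)C)(C/C=C/C)C1=O | intermediate
12 | (1S,5S,6S)-1-[(2E)-but-2-en-1-yl]-6-(2-hydroperoxypropan-2-yl)-4-hydroxy-5-methyl-3-[(2R)-2-methylbutanoyl]bicyclo[3.2.1]oct-3-ene-2,8-dione | CC[C@@H](C)C(=O)C1=C(O)[C@@]2(C)C(=O)[C@](C/C=C/C)(C[C@@H]2C(C)(C)OO)C1=O | intermediate
13 | (1S,5S,6S)-1-[(2E)-but-2-en-1-yl]-4-hydroxy-6-(2-hydroxypropan-2-yl)-5-methyl-3-[(2R)-2-methylbutanoyl]bicyclo[3.2.1]oct-3-ene-2,8-dione | CC[C@@H](C)C(=O)C1=C(O)[C@@]2(C)C(=O)[C@](C/C=C/C)(C[C@@H]2C(C)(C)O)C1=O | intermediate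
14 | 2-methylbut-2-ene | CC=C(C)C | starting material
15 | (1S,5S,6S)-4-hydroxy-6-(2-hydroxypropan-2-yl)-5-methyl-3-[(2R)-2-methylbutanoyl]-1-(3-methylbut-2-en-1-yl)bicyclo[3.2.1]oct-3-ene-2,8-dione | CC[C@@H](C)C(=O)C1=C(O)[C@@]2(C)C(=O)[C@](CC=C(C)C)(C[C@@H]2C(C)(C)O)C1=O | target

## Step count and risks

Total: 7 steps. Longest linear sequence: 7 steps (1 to 15; compounds 2, 5, 8 and 14 are bought partners). Leakage in the chirality transfer of step 5 (Z-alkene or boat pathway) gives the epimer at the quaternary carbon, which is a diastereomer because of the acyl stereocentre and can be removed by chromatography or crystallisation.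

The three steps most likely to fail are steps 4, 5 and 6.

Step 4 may not distinguish the two chelated ortho hydroxyls of 7, or may give SN2' ether. The fallback moves the chiral ether to the para oxygen, where selectivity is secure. It sets out from 4 and comes back at 11. C-Prenylation of 4 (1-bromo-3-methylbut-2-ene, aq. KOH, 0 °C) gives (2R)-2-methyl-1-[2,4,6-trihydroxy-3-methyl-5-(3-methylbut-2-en-1-yl)phenyl]butan-1-one F1. Mitsunobu reaction of its para hydroxyl with (2S)-but-3-en-2-ol gives (2R)-1-{4-[(2R)-but-3-en-2-yloxy]-2,6-dihydroxy-3-methyl-5-(3-methylbut-2-en-1-yl)phenyl}-2-methylbutan-1-one F2; the R ether is needed because the shift now starts from the oxygen on the other side of the reacting carbon. Heating at 135 °C gives 11 by the dearomatising Claisen shift to the prenyl-bearing ortho carbon. The price is the isomer from the shift to the methyl-bearing ortho carbon, (6R)-6-[(2E)-but-2-en-1-yl]-3,5-dihydroxy-6-methyl-2-[(2R)-2-methylbutanoyl]-4-(3-methylbut-2-en-1-yl)cyclohexa-2,4-dien-1-one F3, which is separated by chromatography and may be the major product.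

Step 5 depends on the tertiary ether shifting before the chiral secondary ether. If the chiral ether migrates first to the still unsubstituted carbon, its stereocentre is lost and the quaternary carbon is formed without control. The fallback installs the prenyl group by direct C-alkylation, so that only the chirality-transferring shift remains. It sets out from 4 and comes back at 10. Para-selective silylation (TBSCl, imidazole, DMF) gives (2R)-1-{4-[(tert-butyldimethylsilyl)oxy]-2,6-dihydroxy-3-methylphenyl}-2-methylbutan-1-one F4. Mitsunobu reaction with 8 as in step 4 gives (2R)-1-{6-[(2S)-but-3-en-2-yloxy]-4-[(tert-butyldimethylsilyl)oxy]-2-hydroxy-3-methylphenyl}-2-methylbutan-1-one F5. TBAF in THF gives (2R)-1-{6-[(2S)-but-3-en-2-yloxy]-2,4-dihydroxy-3-methylphenyl}-2-methylbutan-1-one F6. C-Prenylation at the only free ring carbon (1-bromo-3-methylbut-2-ene, aq. KOH, 0 °C) gives 10, which is isolated and heated at 135 °C to 11.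

Step 6 has three risks: capture of the first radical by O2 before it cyclises, competing closure onto the butenyl arm, and exo/endo selectivity at the new methine. The exo preference is argued from sterics and is not certain. The fallback removes O2 from the cyclisation and introduces the hydroxyl afterwards. It sets out from 11 and comes back at 13. Mn(OAc)3·2H2O (2 equiv) and Cu(OAc)2·H2O (1 equiv) in degassed AcOH at rt cyclise 11 in the same 5-exo manner and oxidise the tertiary radical to the alkene, giving (1S,5S,6R)-1-[(2E)-but-2-en-1-yl]-4-hydroxy-5-methyl-3-[(2R)-2-methylbutanoyl]-6-(prop-1-en-2-yl)bicyclo[3.2.1]oct-3-ene-2,8-dione F7. Mukaiyama hydration (Co(acac)2 cat., PhSiH3, O2, i-PrOH, rt) then adds water in the Markovnikov sense to the 1,1-disubstituted alkene, in preference to the 1,2-disubstituted butenyl alkene, and gives 13.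

Further compounds
F1 | step 4 | (2R)-2-methyl-1-[2,4,6-trihydroxy-3-methyl-5-(3-methylbut-2-en-1-yl)phenyl]butan-1-one | CC[C@@H](C)C(=O)c1c(O)c(C)c(O)c(CC=C(C)C)c1O
F2 | step 4 | (2R)-1-{4-[(2R)-but-3-en-2-yloxy]-2,6-dihydroxy-3-methyl-5-(3-methylbut-2-en-1-yl)phenyl}-2-methylbutan-1-one | CC[C@@H](C)C(=O)c1c(O)c(C)c(O[C@H](C)C=C)c(CC=C(C)C)c1O
F3 | step 4 | (6R)-6-[(2E)-but-2-en-1-yl]-3,5-dihydroxy-6-methyl-2-[(2R)-2-methylbutanoyl]-4-(3-methylbut-2-en-1-yl)cyclohexa-2,4-dien-1-one | CC[C@@H](C)C(=O)C1=C(O)C(CC=C(C)C)=C(O)[C@@](C)(C/C=C/C)C1=O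
F4 | step 5 | (2R)-1-{4-[(tert-butyldimethylsilyl)oxy]-2,6-dihydroxy-3-methylphenyl}-2-methylbutan-1-one | CC[C@@H](C)C(=O)c1c(O)c(C)c(O[Si](C)(C)C(C)(C)C)cc1O
F5 | step 5 | (2R)-1-{6-[(2S)-but-3-en-2-yloxy]-4-[(tert-butyldimethylsilyl)oxy]-2-hydroxy-3-methylphenyl}-2-methylbutan-1-one | CC[C@@H](C)C(=O)c1c(O)c(C)c(O[Si](C)(C)C(C)(C)C)cc1O[C@@H](C)C=C
F6 | step 5 | (2R)-1-{6-[(2S)-but-3-en-2-yloxy]-2,4-dihydroxy-3-methylphenyl}-2-methylbutan-1-one | CC[C@@H](C)C(=O)c1c(O)c(C)c(O)cc1O[C@@H](C)C=C
F7 | step 6 | (1S,5S,6R)-1-[(2E)-but-2-en-1-yl]-4-hydroxy-5-methyl-3-[(2R)-2-methylbutanoyl]-6-(prop-1-en-2-yl)bicyclo[3.2.1]oct-3-ene-2,8-dione | CC[C@@H](C)C(=O)C1=C(O)[C@@]2(C)C(=O)[C@](C/C=C/C)(C[C@@H]2C(C)=C)C1=O
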